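## Plan

- Numbering: cadinane locants for the terpene half (C1 and C6 ring-fusion carbons, C7 isopropyl-bearing, C10 methyl-bearing, C4 spiro carbon, C15 the pyran CH2); C16 is the pyran CH(iPr). Ring A is the methoxy dienone, ring B the pyran, ring C the cyclohexene, ring D the isopropyl/methyl ring. The retrosynthesis first cuts O–C4 and C15–C16 of ring B (oxa-Diels–Alder) into heterodiene 23 (ring A, from phloroglucinol) and the exocyclic diene 16 (rings C and D).
- In 16, ring D (C6–C7–C8–C9–C10–C1) is opened at C1–C10 and C10 is rebound to C6, which leads back to spiro[4.5]decenol 14. Ring C of 14 is cut at C4=C5 (metathesis), and its cyclopentane comes from (−)-menthone by Wolff ring contraction.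
- Enabling feature: the quaternary spiro carbon C6 of 14 lies between the carbinol carbon C1 (leaving group) and the C4=C5 bond that carries CH2SiMe3 on C4. A shift of C10 from C6 to C1 makes C6 an allyl-cation terminus, and loss of silicon gives C5=C6 and C4=C15 in one event.
- Forward order: cyclopentane (ring contraction) → quaternary C6 → ring C (metathesis) → ring D (one-carbon ring expansion) → rings A and B joined last by cycloaddition.
- Stereochemistry: C7 and C10 from (−)-menthone; C6 (spiro centre) by enolate addition anti to isopropyl; C1 by hydride reduction, then stereospecific migration with inversion; C4 and C16 by the endo cycloaddition on the face anti to isopropyl.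

Key step: step 9

Remark: (−)-menthone is taken as the (2S,5R) enantiomer, whose two stereocentres map onto C7 and C10; the enolisable triketones 20–23 are each written as one tautomer.

## Route

Step 1
Reactants: 1 (−)-menthone, (2S,5R)-5-methyl-2-(propan-2-yl)cyclohexan-1-one
Product: 3 (3R,6S)-2-diazo-3-methyl-6-(propan-2-yl)cyclohexan-1-one, via trifluoroacetyl ketone 2 (not isolated)
Conditions: LiN(SiMe3)2, THF, −78 °C; CF3CO2CH2CF3, −78 °C; aq. HCl; then MsN3, Et3N, H2O, MeCN, 23 °C
Reagents that add atoms: methanesulfonyl azide, CS(=O)(=O)N=[N+]=[N-]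
Why: Regitz-type detrifluoroacetylative diazo transfer: the kinetic lithium enolate forms at the methylene carbon, is activated as the trifluoroacetyl ketone and exchanges that group for N2, so the isopropyl-bearing α-stereocentre is not enolised.

Step 2
Reactants: 3 (3R,6S)-2-diazo-3-methyl-6-(propan-2-yl)cyclohexan-1-one
Product: 5 methyl (2R,5S)-2-methyl-5-(propan-2-yl)cyclopentane-1-carboxylate (both C1 epimers), via ketene 4 (not isolated)
Conditions: hν (medium-pressure Hg lamp, Pyrex), MeOH, 0 °C
Reagents that add atoms: methanol, CO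
Why: Photochemical Wolff rearrangement: the isopropyl-bearing carbon migrates with retention from the carbonyl to the carbene carbon and methanol captures the ketene, so the six-membered ring of menthone is contracted to a cyclopentane that keeps both stereocentres (the ester-bearing carbon is planarised in step 3).

Step 3
Reactants: 5 methyl (2R,5S)-2-methyl-5-(propan-2-yl)cyclopentane-1-carboxylate; 6 phenyl vinyl sulfoxide
Product: 7 methyl (1S,2R,5S)-2-methyl-1-[2-(phenylsulfinyl)ethyl]-5-(propan-2-yl)cyclopentane-1-carboxylate (mixture at sulfur)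
Conditions: LiN(iPr)2, THF, −78 °C; then 6, −78 → 0 °C; aq. NH4Cl
Reagents that add atoms: none
Why: Michael addition of the tetrasubstituted ester enolate to an aryl vinyl sulfoxide (vinyl cation equivalent) should occur on the ring face flanked by the methyl group and anti to the bulkier isopropyl group, which sets the quaternary carbon C6 with the two-carbon arm cis to methyl and the ester cis to isopropyl.

Step 4
Reactants: 7 methyl (1S,2R,5S)-2-methyl-1-[2-(phenylsulfinyl)ethyl]-5-(propan-2-yl)cyclopentane-1-carboxylate
Product: 8 methyl (1S,2R,5S)-1-ethenyl-2-methyl-5-(propan-2-yl)cyclopentane-1-carboxylate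
Conditions: toluene, CaCO3, 110 °C
Reagents that add atoms: none
Why: Thermal syn-elimination of the sulfoxide (sulfoxide pyrolysis) can only take a hydrogen from the CH2 next to the quaternary carbon and thus unveils the vinyl group, no stereocentre being involved.

Step 5
Reactants: 8 methyl (1S,2R,5S)-1-ethenyl-2-methyl-5-(propan-2-yl)cyclopentane-1-carboxylate
Product: 10 1-[(1S,2R,5S)-1-ethenyl-2-methyl-5-(propan-2-yl)cyclopentyl]ethan-1-one, via silyl ketone 9 (not isolated)
Conditions: LiCH2SiMe3 (2.5 equiv), pentane–THF, 0 → 23 °C; then MeOH, 23 °C; aq. NH4Cl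
Reagents that add atoms: (trimethylsilyl)methyllithium, [Li]C[Si](C)(C)C
Why: Acylation of (trimethylsilyl)methyllithium by the hindered ester stops at the ketone stage because the α-silyl ketone is at once enolised by a second equivalent, and methanolysis of the C–Si bond then gives the methyl ketone (a Peterson-type reagent used as a methyl anion equivalent).

Step 6
Reactants: 10 1-[(1S,2R,5S)-1-ethenyl-2-methyl-5-(propan-2-yl)cyclopentyl]ethan-1-one; 11 [2-(chloromethyl)prop-2-en-1-yl]trimethylsilane
Product: 12 1-[(1S,2R,5S)-1-ethenyl-2-methyl-5-(propan-2-yl)cyclopentyl]-5-[(trimethylsilyl)methyl]hex-5-en-1-one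
Conditions: LiN(iPr)2, THF, −78 °C; then 11, NaI (10 mol %), −78 → 0 °C
Reagents that add atoms: none
Why: The methyl group is the only enolisable position of 10, so kinetic enolate alkylation with the allylic chloride (SN2 and SN2' give the same product) attaches the 2-(silylmethyl)allyl unit that supplies C3, C4 and C15.

Step 7
Reactants: 12 1-[(1S,2R,5S)-1-ethenyl-2-methyl-5-(propan-2-yl)cyclopentyl]-5-[(trimethylsilyl)methyl]hex-5-en-1-one
Product: 13 (1R,4S,5S)-1-methyl-4-(propan-2-yl)-9-[(trimethylsilyl)methyl]spiro[4.5]dec-9-en-6-one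
Conditions: second-generation Grubbs catalyst (H2IMes)(PCy3)Cl2Ru=CHPh (5 mol %), CH2Cl2, 40 °C
Reagents that add atoms: none
Why: Ring-closing metathesis between the vinyl group and the 1,1-disubstituted alkene forms the six-membered ring C as a trisubstituted cyclohexene, driven by loss of ethene, the allylsilane and ketone being inert to the ruthenium carbene.

Step 8
Reactants: 13 (1R,4S,5S)-1-methyl-4-(propan-2-yl)-9-[(trimethylsilyl)methyl]spiro[4.5]dec-9-en-6-one
Product: 14 (1R,4S,5S,6R)-1-methyl-4-(propan-2-yl)-9-[(trimethylsilyl)methyl]spiro[4.5]dec-9-en-6-ol (hydroxyl cis to the isopropyl-bearing ring carbon)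
Conditions: NaBH4, MeOH, 0 °C
Reagents that add atoms: none
Why: Hydride addition to the ketone should occur from the face remote from the isopropyl group of the adjacent cyclopentane carbon (steric approach control, axial attack anti to that pseudo-axial carbon), which places the new hydroxyl at C1 cis to the isopropyl-bearing carbon C7 and anti to C10.

Step 9
Reactants: 14 (1R,4S,5S,6R)-1-methyl-4-(propan-2-yl)-9-[(trimethylsilyl)methyl]spiro[4.5]dec-9-en-6-ol
Product: 16 (1S,4R,4aR)-4-methyl-7-methylidene-1-(propan-2-yl)-1,2,3,4,4a,5,6,7-octahydronaphthalene, via triflate 15 (not isolated)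
Conditions: (CF3SO2)2O, 2,6-lutidine, CH2Cl2, −78 → 0 °C; aq. NaHCO3
Reagents that add atoms: none
Why: Proposed new method: O-triflation of 14 gives 15, in whose half-chair with the triflate axial the C6–C10 bond of the cyclopentane is anti-periplanar to the C1–O bond and parallel to the p orbitals of the C4=C5 allylsilane, so ionisation at C1 should be concerted with a suprafacial 1,2-shift of C10 from C6 to C1, the positive charge emerging as a C6–C5–C4 allyl cation whose C4 terminus is β to silicon and which collapses by loss of Me3Si+ (as Me3SiOTf) to the conjugated C5=C6/C4=C15 diene. The closest known reaction types are the solvolytic Wagner–Meerwein ring expansion of spiro[4.5]decan-6-yl sulfonates to octalins and the 1,4-elimination of δ-silyl allylic cations (vinylogous Peterson elimination) used to terminate cationic cascades. No ring is closed by cyclisation: the five-membered ring grows by one carbon into six-membered ring D through the shift, while ring C is kept. The single new stereocentre C1 is set stereospecifically by inversion at the carbinol carbon with retention at migrating C10, so it follows from the C1–O configuration (step 8) and the spiro configuration (step 3), and C7 and C10 are untouched. The step needs migration of C10 in preference to C7, to the vinylic C5 and to hydride, which the anti-periplanar, allylically assisted alignment should secure, and it needs both new double bonds in defined positions without loss of a proton from C1 or C7, which the silyl terminator secures. The main competitor, three-membered ring closure by the allylsilane carbon C5 onto C1, requires the less favoured equatorial-triflate conformer and builds a strained bicyclo[3.1.0]hexane, and is therefore expected to be slower.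

Step 10
Reactants: 17 phloroglucinol (benzene-1,3,5-triol); 18 2-methylpropanoyl chloride
Product: 19 2-methyl-1-(2,4,6-trihydroxyphenyl)propan-1-one
Conditions: AlCl3, PhNO2–CH2Cl2, 0 → 40 °C; aq. HCl
Reagents that add atoms: none
Why: Friedel–Crafts acylation of the electron-rich phloroglucinol stops after one acyl group because the ketone deactivates the ring.

Step 11
Reactants: 19 2-methyl-1-(2,4,6-trihydroxyphenyl)propan-1-one
Product: 20 3,5-dihydroxy-4,6,6-trimethyl-2-(2-methylpropanoyl)cyclohexa-2,4-dien-1-one
Conditions: NaOMe (4 equiv), MeI (3.1 equiv), MeOH, 0 → 23 °C; aq. HCl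
Reagents that add atoms: iodomethane, CI
Why: Base-mediated C-methylation of the acylphloroglucinol polyanion (dearomatising alkylation) places two methyl groups on one free ring carbon and one on the other, the limited amount of MeI stopping the sequence before a fourth methylation.

Step 12
Reactants: 20 3,5-dihydroxy-4,6,6-trimethyl-2-(2-methylpropanoyl)cyclohexa-2,4-dien-1-one
Product: 21 3-hydroxy-5-methoxy-4,6,6-trimethyl-2-(2-methylpropanoyl)cyclohexa-2,4-dien-1-one (tasmanone)
Conditions: Me3SiCHN2, toluene–MeOH (4:1), 0 °C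
Reagents that add atoms: (trimethylsilyl)diazomethane, C[Si](C)(C)C=[N+]=[N-]
Why: Methylation of a vinylogous acid by a diazoalkane should take place at the only enol hydroxyl that is not held in the intramolecular hydrogen bond to the acyl carbonyl, the one between the C-methyl and the gem-dimethyl carbon.

Step 13
Reactants: 21 3-hydroxy-5-methoxy-4,6,6-trimethyl-2-(2-methylpropanoyl)cyclohexa-2,4-dien-1-one
Product: 22 3-hydroxy-2-(1-hydroxy-2-methylpropyl)-5-methoxy-4,4,6-trimethylcyclohexa-2,5-dien-1-one (racemic carbinol)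
Conditions: NaBH4, THF–MeOH, 0 °C; aq. NH4Cl
Reagents that add atoms: none
Why: Borohydride reduces the side-chain ketone of the enolised β-triketone to the carbinol, the ring carbonyls being deactivated as vinylogous ester and enolate.

Step 14
Reactants: 16 (1S,4R,4aR)-4-methyl-7-methylidene-1-(propan-2-yl)-1,2,3,4,4a,5,6,7-octahydronaphthalene; 22 3-hydroxy-2-(1-hydroxy-2-methylpropyl)-5-methoxy-4,4,6-trimethylcyclohexa-2,5-dien-1-one
Product: 24 CNP0194760.3, (2S,4R,4a'R,5'R,8'S)-7-methoxy-5',6,8,8-tetramethyl-4,8'-di(propan-2-yl)-3,3',4,4',4a',5',6',7'-octahydro-8'H-spiro[chromene-2,2'-naphthalen]-5(8H)-one, via heterodiene 23 (not isolated)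
Conditions: p-TsOH·H2O (10 mol %), 4 Å molecular sieves, CH2Cl2, 0 → 23 °C
Reagents that add atoms: none
Why: Acid-catalysed dehydration of 22 gives the α-alkylidene β-diketone 23, which should add to the terminal C4=C15 bond of 16 in an inverse-electron-demand oxa-Diels–Alder reaction (six-membered ring B; oxygen of the carbonyl next to the gem-dimethyl carbon to the more substituted C4, C16 to C15), the endo position of the C5=C6 vinyl unit fixing C16 relative to C4 and approach to the diene face opposite the pseudo-axial isopropyl group at C7 fixing both relative to ring D.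

## Compound list

1 | (−)-menthone, (2S,5R)-5-methyl-2-(propan-2-yl)cyclohexan-1-one | CC(C)[C@@H]1CC[C@@H](C)CC1=O | starting material
2 | (3R,6S)-3-methyl-6-(propan-2-yl)-2-(trifluoroacetyl)cyclohexan-1-one (not isolated) | CC(C)[C@@H]1CC[C@@H](C)C(C(=O)C(F)(F)F)C1=O | intermediate
3 | (3R,6S)-2-diazo-3-methyl-6-(propan-2-yl)cyclohexan-1-one | CC(C)[C@@H]1CC[C@@H](C)C(=[N+]=[N-])C1=O | intermediate
4 | [(2R,5S)-2-methyl-5-(propan-2-yl)cyclopentylidene]methanone, ketene (not isolated) | CC(C)[C@@H]1CC[C@@H](C)C1=C=O | intermediate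
5 | methyl (2R,5S)-2-methyl-5-(propan-2-yl)cyclopentane-1-carboxylate (C1 epimers) | CC(C)[C@@H]1CC[C@@H](C)C1C(=O)OC | intermediate
6 | phenyl vinyl sulfoxide | C=CS(=O)c1ccccc1 | starting material
7 | methyl (1S,2R,5S)-2-methyl-1-[2-(phenylsulfinyl)ethyl]-5-(propan-2-yl)cyclopentane-1-carboxylate | CC(C)[C@@H]1CC[C@@H](C)[C@]1(CCS(=O)c1ccccc1)C(=O)OC | intermediate
8 | methyl (1S,2R,5S)-1-ethenyl-2-methyl-5-(propan-2-yl)cyclopentane-1-carboxylate | CC(C)[C@@H]1CC[C@@H](C)[C@]1(C=C)C(=O)OC | intermediate
9 | 1-[(1S,2R,5S)-1-ethenyl-2-methyl-5-(propan-2-yl)cyclopentyl]-2-(trimethylsilyl)ethan-1-one (not isolated) | CC(C)[C@@H]1CC[C@@H](C)[C@]1(C=C)C(=O)C[Si](C)(C)C | intermediate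
10 | 1-[(1S,2R,5S)-1-ethenyl-2-methyl-5-(propan-2-yl)cyclopentyl]ethan-1-one | CC(C)[C@@H]1CC[C@@H](C)[C@]1(C=C)C(C)=O | intermediate
11 | [2-(chloromethyl)prop-2-en-1-yl]trimethylsilane | C=C(CCl)C[Si](C)(C)C | starting material
12 | 1-[(1S,2R,5S)-1-ethenyl-2-methyl-5-(propan-2-yl)cyclopentyl]-5-[(trimethylsilyl)methyl]hex-5-en-1-one | CC(C)[C@@H]1CC[C@@H](C)[C@]1(C=C)C(=O)CCC(=C)C[Si](C)(C)C | intermediate
13 | (1R,4S,5S)-1-methyl-4-(propan-2-yl)-9-[(trimethylsilyl)methyl]spiro[4.5]dec-9-en-6-one | CC(C)[C@@H]1CC[C@@H](C)[C@@]12C=C(C[Si](C)(C)C)CCC2=O | intermediate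
14 | (1R,4S,5S,6R)-1-methyl-4-(propan-2-yl)-9-[(trimethylsilyl)methyl]spiro[4.5]dec-9-en-6-ol | CC(C)[C@@H]1CC[C@@H](C)[C@@]12C=C(C[Si](C)(C)C)CC[C@H]2O | intermediate
15 | (1R,4S,5S,6R)-1-methyl-4-(propan-2-yl)-9-[(trimethylsilyl)methyl]spiro[4.5]dec-9-en-6-yl trifluoromethanesulfonate (not isolated) | CC(C)[C@@H]1CC[C@@H](C)[C@@]12C=C(C[Si](C)(C)C)CC[C@H]2OS(=O)(=O)C(F)(F)F | intermediate
16 | (1S,4R,4aR)-4-methyl-7-methylidene-1-(propan-2-yl)-1,2,3,4,4a,5,6,7-octahydronaphthalene | C=C1C=C2[C@H](C(C)C)CC[C@@H](C)[C@H]2CC1 | intermediate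
17 | phloroglucinol | Oc1cc(O)cc(O)c1 | starting material
18 | 2-methylpropanoyl chloride | CC(C)C(Cl)=O | starting material
19 | 2-methyl-1-(2,4,6-trihydroxyphenyl)propan-1-one | CC(C)C(=O)c1c(O)cc(O)cc1O | intermediate
20 | 3,5-dihydroxy-4,6,6-trimethyl-2-(2-methylpropanoyl)cyclohexa-2,4-dien-1-one | CC(C)C(=O)C1=C(O)C(C)=C(O)C(C)(C)C1=O | intermediate
21 | 3-hydroxy-5-methoxy-4,6,6-trimethyl-2-(2-methylpropanoyl)cyclohexa-2,4-dien-1-one | COC1=C(C)C(O)=C(C(=O)C(C)C)C(=O)C1(C)C | intermediate
22 | 3-hydroxy-2-(1-hydroxy-2-methylpropyl)-5-methoxy-4,4,6-trimethylcyclohexa-2,5-dien-1-one | COC1=C(C)C(=O)C(C(O)C(C)C)=C(O)C1(C)C | intermediate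
23 | 5-methoxy-4,6,6-trimethyl-2-(2-methylpropylidene)cyclohex-4-ene-1,3-dione (not isolated) | COC1=C(C)C(=O)C(=CC(C)C)C(=O)C1(C)C | intermediate
24 | CNP0194760.3 | COC1=C(C)C(=O)C2=C(O[C@]3(C=C4[C@H](C(C)C)CC[C@@H](C)[C@H]4CC3)C[C@@H]2C(C)C)C1(C)C | target

## Step count and risks

Total step count: 14. Longest linear sequence: 10 steps (steps 1–9 and 14).

Steps most likely to fail:

1. Step 9 (Proposed new method). What may go wrong: participation of the allylsilane double bond at the ionising carbon (three-membered ring closure), plain elimination of the triflate, or protodesilylation before the alkyl shift. Fallback with known chemistry, setting out from 10 and coming back at 16: the silyl terminator is given up and the ring expansion is run as a classical buffered solvolysis. Enolate allylation of 10 (LiN(iPr)2, allyl bromide) gives 1-[(1S,2R,5S)-1-ethenyl-2-methyl-5-(propan-2-yl)cyclopentyl]pent-4-en-1-one F1. Ring-closing metathesis gives the des-silyl spiro enone, 1-methyl-4-(propan-2-yl)spiro[4.5]dec-9-en-6-one F2. NaBH4 gives the corresponding spiro alcohol F3, and MsCl/Et3N its methanesulfonate F4. Solvolysis of F4 (acetone–water, CaCO3, 60 °C), the long-known Wagner–Meerwein ring expansion of spiro[4.5]decan-6-yl sulfonates, here with capture of the allyl cation by water, gives (4aR,5R,8S)-5-methyl-8-(propan-2-yl)-2,3,4,4a,5,6,7,8-octahydronaphthalen-2-ol F5 together with its tertiary allylic isomer. Both are oxidised by pyridinium chlorochromate [C5H5NH][CrO3Cl] (direct oxidation and Dauben–Babler transposition) to (4aR,5R,8S)-5-methyl-8-(propan-2-yl)-4,4a,5,6,7,8-hexahydronaphthalen-2(3H)-one F6. Wittig methylenation (Ph3P=CH2) returns 16.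

2. Step 14. What may go wrong: poor facial and endo/exo discrimination in the cycloaddition, and acid-induced isomerisation of the exocyclic diene before it reacts. Fallback, setting out from 16 and 22 and coming back at 24: substrate control is replaced by catalyst control. 23 is generated and activated by a chiral BINOL-derived phosphoric acid at low temperature, whose hydrogen-bonded complex with the heterodiene dictates the face at C16, the matched catalyst enantiomer being chosen. No new compound is made (F0).

3. Step 3. What may go wrong: sluggish conjugate addition of the hindered tetrasubstituted enolate, reversal of the addition, or insufficient facial selectivity. Fallback, setting out from 5 and coming back at 13: the two-carbon arm is brought in by alkylation with a small, very reactive electrophile and the double bond is then moved. Enolate allylation of 5 (LiN(iPr)2, allyl bromide) gives methyl (2R,5S)-2-methyl-5-(propan-2-yl)-1-(prop-2-en-1-yl)cyclopentane-1-carboxylate F7. Alkene isomerisation with RuHCl(CO)(PPh3)3 (toluene, 80 °C) gives the (E)-prop-1-enyl ester F8. LiCH2SiMe3 then MeOH gives the prop-1-enyl methyl ketone F9, and alkylation with 11 gives the prop-1-enyl analogue of 12, F10. Ring-closing metathesis of F10, with loss of propene, gives 13.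

Further compounds
F1 | step 9 | 1-[(1S,2R,5S)-1-ethenyl-2-methyl-5-(propan-2-yl)cyclopentyl]pent-4-en-1-one | CC(C)[C@@H]1CC[C@@H](C)[C@]1(C=C)C(=O)CCC=C
F2 | step 9 | 1-methyl-4-(propan-2-yl)spiro[4.5]dec-9-en-6-one (des-silyl analogue of 13) | CC(C)[C@@H]1CC[C@@H](C)[C@@]12C=CCCC2=O
F3 | step 9 | 1-methyl-4-(propan-2-yl)spiro[4.5]dec-9-en-6-ol (des-silyl analogue of 14) | CC(C)[C@@H]1CC[C@@H](C)[C@@]12C=CCC[C@H]2O
F4 | step 9 | 1-methyl-4-(propan-2-yl)spiro[4.5]dec-9-en-6-yl methanesulfonate | CC(C)[C@@H]1CC[C@@H](C)[C@@]12C=CCC[C@H]2OS(C)(=O)=O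
F5 | step 9 | (4aR,5R,8S)-5-methyl-8-(propan-2-yl)-2,3,4,4a,5,6,7,8-octahydronaphthalen-2-ol | OC1C=C2[C@H](C(C)C)CC[C@@H](C)[C@H]2CC1
F6 | step 9 | (4aR,5R,8S)-5-methyl-8-(propan-2-yl)-4,4a,5,6,7,8-hexahydronaphthalen-2(3H)-one | O=C1C=C2[C@H](C(C)C)CC[C@@H](C)[C@H]2CC1
F0 | step 14 | none | none
F7 | step 3 | methyl (2R,5S)-2-methyl-5-(propan-2-yl)-1-(prop-2-en-1-yl)cyclopentane-1-carboxylate | CC(C)[C@@H]1CC[C@@H](C)[C@]1(CC=C)C(=O)OC
F8 | step 3 | methyl (2R,5S)-2-methyl-5-(propan-2-yl)-1-[(E)-prop-1-en-1-yl]cyclopentane-1-carboxylate | CC(C)[C@@H]1CC[C@@H](C)[C@]1(/C=C/C)C(=O)OC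
F9 | step 3 | 1-{(2R,5S)-2-methyl-5-(propan-2-yl)-1-[(E)-prop-1-en-1-yl]cyclopentyl}ethan-1-one | CC(C)[C@@H]1CC[C@@H](C)[C@]1(/C=C/C)C(C)=O
F10 | step 3 | 1-{(2R,5S)-2-methyl-5-(propan-2-yl)-1-[(E)-prop-1-en-1-yl]cyclopentyl}-5-[(trimethylsilyl)methyl]hex-5-en-1-one | CC(C)[C@@H]1CC[C@@H](C)[C@]1(/C=C/C)C(=O)CCC(=C)C[Si](C)(C)C
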